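**Retrosynthetic overview**

1. Target 35 ← BBr3 cleavage of six methyl ethers ← oxidation of two aryl C–B bonds ← indane 5,7-bis(boronate) 33.
2. Key disconnection: the resorcinol benzo ring C3a–C4–C5–C6–C7–C7a of the indane, whose C4–H presses on the aryl group of the Z-configured exocyclic C3=CH alkene. It is made last by a (2+2+2) cycloaddition of 1,6-diyne 31 (alkynes on C1 and C3) with ethynylboronate 32, so the cyclopentane and the benzene ring close together while C3 carries only a slim alkyne.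
3. 31 ← alkynyltrifluoroborate relay ← Corey–Fuchs homologation of aldehyde 26 ← Ireland–Claisen rearrangement of ester 21, which sets C1, C2 and the Z enyne by chirality transfer from one carbinol centre.
4. Carbinol 19 ← Sonogashira coupling ← trans-hydrostannation/iodination ← asymmetric alkynylation of dihydrobenzofuran aldehyde 12.
5. 12 ← formylation ← dihydrofuran ring (formed first) by enantioselective rhodium-carbene C–H insertion and C2 epimerisation. Ring order: dihydrofuran, then cyclopentane and benzene in one step.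

Key step: step 16

Abbreviation: Ar* = (2S,3S)-3-(3,5-dimethoxyphenyl)-2-(4-methoxyphenyl)-2,3-dihydro-1-benzofuran-5-yl. The indane is numbered C1 (4-oxyphenyl), C2 (3,5-dioxyphenyl), C3 (alkylidene).

Assumption: the senses of induction written for Rh2(S-PTAD)4 (step 3) and for (R)-BINOL/Ti(OiPr)4 (step 6) follow the usual models; both steps are purely reagent-controlled, so the antipodal catalyst would serve unchanged if a sense proved opposite.

**Route**

Step 1
Reactants: 1 5-bromo-2-hydroxybenzonitrile; 2 4-methoxybenzyl chloride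
Product: 3 5-bromo-2-[(4-methoxyphenyl)methoxy]benzonitrile
Conditions: K2CO3, KI (cat.), DMF, 60 °C
Reagents that add atoms: none
Why: Williamson etherification of the phenoxide with a reactive benzylic chloride; nitrile and aryl bromide are inert, and the new O–CH2 group is the later C2 of the dihydrofuran.

Step 2
Reactants: 3 5-bromo-2-[(4-methoxyphenyl)methoxy]benzonitrile; 4 1-bromo-3,5-dimethoxybenzene
Product: 7 {5-bromo-2-[(4-methoxyphenyl)methoxy]phenyl}(3,5-dimethoxyphenyl)methanone hydrazone, via 3,5-dimethoxyphenylmagnesium bromide 5 (not isolated), via diaryl N-H ketimine 6 (not isolated)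
Conditions: Mg, THF, reflux; 3, THF, reflux; MeOH, 0 °C; then N2H4·H2O, AcOH (cat.), EtOH, 70 °C
Reagents that add atoms: hydrazine hydrate, NN.O
Why: Grignard addition to the nitrile stops at the magnesium ketimide, and after protonation the N–H ketimine undergoes transimination with hydrazine (loss of NH3), giving the hydrazone without an acidic ketone hydrolysis that could endanger the benzylic ether.

Step 3
Reactants: 7 {5-bromo-2-[(4-methoxyphenyl)methoxy]phenyl}(3,5-dimethoxyphenyl)methanone hydrazone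
Product: 9 (2R,3S)-5-bromo-3-(3,5-dimethoxyphenyl)-2-(4-methoxyphenyl)-2,3-dihydro-1-benzofuran (cis), via diaryldiazomethane 8 (not isolated)
Conditions: MnO2, MeCN, 0 °C; then Rh2(S-PTAD)4 [dirhodium tetrakis((S)-1-adamantyl-N-phthalimidoacetate)] (1 mol%), 0 °C → rt
Reagents that add atoms: none
Why: Hydrazone dehydrogenation gives the donor/donor diazo compound, whose rhodium carbene inserts into the benzylic O–CH2 bond (enantioselective 1,5 C–H insertion) and closes the dihydrofuran; the chiral carboxylate ligands set C3 as S and the concerted insertion gives the cis C2.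

Step 4
Reactants: 9 (2R,3S)-5-bromo-3-(3,5-dimethoxyphenyl)-2-(4-methoxyphenyl)-2,3-dihydro-1-benzofuran
Product: 10 (2S,3S)-5-bromo-3-(3,5-dimethoxyphenyl)-2-(4-methoxyphenyl)-2,3-dihydro-1-benzofuran (trans)
Conditions: TFA, CH2Cl2, 0 °C → rt
Reagents that add atoms: none
Why: Acid-mediated epimerisation: reversible ionisation of the C2–O bond to the 4-methoxybenzylic cation and reclosure by the phenol should give the thermodynamic trans isomer, with C3 untouched.

Step 5
Reactants: 10 (2S,3S)-5-bromo-3-(3,5-dimethoxyphenyl)-2-(4-methoxyphenyl)-2,3-dihydro-1-benzofuran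
Product: 12 (2S,3S)-3-(3,5-dimethoxyphenyl)-2-(4-methoxyphenyl)-2,3-dihydro-1-benzofuran-5-carbaldehyde (Ar*-CHO), via aryllithium 11 (not isolated)
Conditions: n-BuLi, THF, −78 °C; DMF, −78 → 0 °C; H2O
Reagents that add atoms: N,N-dimethylformamide, CN(C)C=O
Why: Bromine–lithium exchange followed by formylation with DMF; at −78 °C exchange is far faster than any deprotonation at the dihydrofuran.

Step 6
Reactants: 12 Ar*-CHO; 13 1-ethynyl-3,5-dimethoxybenzene
Product: 15 (1S)-1-Ar*-3-(3,5-dimethoxyphenyl)prop-2-yn-1-ol, via alkynyl(ethyl)zinc 14 (not isolated)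
Conditions: Et2Zn, toluene, reflux (13); then (R)-BINOL (20 mol%), Ti(OiPr)4 (50 mol%), Et2O, rt; 12, rt; aqueous work-up
Reagents that add atoms: none
Why: Catalytic asymmetric alkynylzinc addition to an aromatic aldehyde; the (R)-BINOL–titanium complex directs the alkynyl group to the Re face of the formyl group and so sets the carbinol as S, independently of the remote dihydrofuran centres.

Step 7
Reactants: 15 (1S)-1-Ar*-3-(3,5-dimethoxyphenyl)prop-2-yn-1-ol
Product: 17 (1S,2Z)-1-Ar*-3-(3,5-dimethoxyphenyl)-2-iodoprop-2-en-1-ol, via alkenylstannane 16 (not isolated)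
Conditions: [Cp*RuCl]4 (2.5 mol%), Bu3SnH, CH2Cl2, rt; then I2, 2,6-lutidine, 0 °C
Reagents that add atoms: iodine, II
Why: Hydroxyl-directed ruthenium-catalysed trans-hydrostannation places tin on the alkyne carbon next to the carbinol and hydrogen trans to it, and iododestannylation proceeds with retention, so iodine ends cis to the dimethoxyphenyl group and the carbinol carbon trans to it.

Step 8
Reactants: 17 (1S,2Z)-1-Ar*-3-(3,5-dimethoxyphenyl)-2-iodoprop-2-en-1-ol; 18 trimethylsilylacetylene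
Product: 19 (1S,2E)-1-Ar*-2-[(3,5-dimethoxyphenyl)methylidene]-4-(trimethylsilyl)but-3-yn-1-ol
Conditions: Pd(PPh3)2Cl2 (3 mol%), CuI (5 mol%), Et3N, THF, rt
Reagents that add atoms: none
Why: Sonogashira coupling of an alkenyl iodide with retention of alkene geometry; the free hydroxyl is tolerated.

Step 9
Reactants: 19 (1S,2E)-1-Ar*-2-[(3,5-dimethoxyphenyl)methylidene]-4-(trimethylsilyl)but-3-yn-1-ol; 20 4-methoxyphenylacetic acid
Product: 21 (1S,2E)-1-Ar*-2-[(3,5-dimethoxyphenyl)methylidene]-4-(trimethylsilyl)but-3-yn-1-yl (4-methoxyphenyl)acetate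
Conditions: DCC, DMAP (cat.), CH2Cl2, 0 °C
Reagents that add atoms: none
Why: Steglich esterification under neutral conditions, which avoids ionisation of the benzylic allylic carbinol whose configuration must be kept.

Step 10
Reactants: 21 (1S,2E)-1-Ar*-2-[(3,5-dimethoxyphenyl)methylidene]-4-(trimethylsilyl)but-3-yn-1-yl (4-methoxyphenyl)acetate
Product: 24 (2R,3R,4Z)-5-Ar*-3-(3,5-dimethoxyphenyl)-2-(4-methoxyphenyl)-4-[(trimethylsilyl)ethynyl]pent-4-enoic acid, via (Z)-silyl ketene acetal 22 (not isolated), via trimethylsilyl ester 23 (not isolated)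
Conditions: LiHMDS, THF–DMPU, −78 °C; TMSCl, −78 °C → rt; aq. citric acid
Reagents that add atoms: none
Why: Ireland–Claisen rearrangement through a chair in which Ar* on the (S)-carbinol carbon, the dimethoxyphenyl group of the E alkene and the aryl group of the Z ketene acetal (the geometry arylacetates adopt on enolisation in a polar medium) are all equatorial; this transfers chirality to C1 (R) and C2 (R) and leaves Ar* cis to the linear alkynyl group, i.e. the Z enyne.

Step 11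
Reactants: 24 (2R,3R,4Z)-5-Ar*-3-(3,5-dimethoxyphenyl)-2-(4-methoxyphenyl)-4-[(trimethylsilyl)ethynyl]pent-4-enoic acid
Product: 25 (2R,3R,4Z)-5-Ar*-3-(3,5-dimethoxyphenyl)-2-(4-methoxyphenyl)-4-[(trimethylsilyl)ethynyl]pent-4-en-1-ol
Conditions: LiAlH4, THF, 0 °C; H2O/NaOH work-up
Reagents that add atoms: none
Why: Hydride reduction of the carboxylic acid; the carboxylate cannot epimerise C1 and the silylated enyne has no directing hydroxyl for hydroalumination.

Step 12
Reactants: 25 (2R,3R,4Z)-5-Ar*-3-(3,5-dimethoxyphenyl)-2-(4-methoxyphenyl)-4-[(trimethylsilyl)ethynyl]pent-4-en-1-ol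
Product: 26 (2R,3R,4Z)-5-Ar*-3-(3,5-dimethoxyphenyl)-2-(4-methoxyphenyl)-4-[(trimethylsilyl)ethynyl]pent-4-enal
Conditions: Dess–Martin periodinane, NaHCO3, CH2Cl2, 0 °C; used crude
Reagents that add atoms: none
Why: Buffered Dess–Martin oxidation gives the α-aryl aldehyde without base, and immediate use should prevent epimerisation at C1.

Step 13
Reactants: 26 (2R,3R,4Z)-5-Ar*-3-(3,5-dimethoxyphenyl)-2-(4-methoxyphenyl)-4-[(trimethylsilyl)ethynyl]pent-4-enal
Product: 27 (3S,4R,5Z)-6-Ar*-1,1-dibromo-4-(3,5-dimethoxyphenyl)-3-(4-methoxyphenyl)-5-[(trimethylsilyl)ethynyl]hexa-1,5-diene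
Conditions: CBr4, PPh3, Zn, CH2Cl2, rt (ylide preformed); then 26, 0 °C → rt
Reagents that add atoms: carbon tetrabromide, BrC(Br)(Br)Br
Why: Corey–Fuchs dibromo-olefination with a non-basic phosphorus ylide adds the carbon that becomes C7 while sparing the α-aryl centre (its descriptor changes to S only through ligand priorities).

Step 14
Reactants: 27 (3S,4R,5Z)-6-Ar*-1,1-dibromo-4-(3,5-dimethoxyphenyl)-3-(4-methoxyphenyl)-5-[(trimethylsilyl)ethynyl]hexa-1,5-diene
Product: 30 potassium {(3R,4R,5Z)-6-Ar*-4-(3,5-dimethoxyphenyl)-5-ethynyl-3-(4-methoxyphenyl)hex-5-en-1-yn-1-yl}trifluoroborate, via lithium acetylide 28 (not isolated), via silylated alkynyltrifluoroborate 29 (not isolated)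
Conditions: n-BuLi (2.1 equiv), THF, −78 °C; B(OMe)3, −78 → −20 °C; KHF2 (aq), → rt; then MeOH, K2CO3 (cat.), rt
Reagents that add atoms: trimethyl borate, COB(OC)OC; potassium hydrogen difluoride, F.[F-].[K+]
Why: Second stage of the Corey–Fuchs reaction (bromine–lithium exchange and Fritsch–Buttenberg–Wiechell shift) gives the C1 acetylide while the enyne alkyne is still silylated, so boron goes to one alkyne only; the tetracoordinate trifluoroborate then survives the fluoride/methanol C–Si cleavage that a C(sp)–B pinacol ester would not.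

Step 15
Reactants: 30 potassium {(3R,4R,5Z)-6-Ar*-4-(3,5-dimethoxyphenyl)-5-ethynyl-3-(4-methoxyphenyl)hex-5-en-1-yn-1-yl}trifluoroborate
Product: 31 2-[(3R,4R,5Z)-6-Ar*-4-(3,5-dimethoxyphenyl)-5-ethynyl-3-(4-methoxyphenyl)hex-5-en-1-yn-1-yl]-4,4,5,5-tetramethyl-1,3,2-dioxaborolane
Conditions: TMSCl, pinacol, Et3N, MeCN, 0 °C → rt; filtered under argon, used crude
Reagents that add atoms: pinacol, CC(C)(O)C(C)(C)O
Why: Trifluoroborate-to-boronic-ester interconversion: chlorosilane abstracts fluoride as Me3SiF, pinacol esterifies boron and the amine takes up HCl, so the moisture-sensitive alkynylboronate is made last and without water.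

Step 16
Reactants: 31 2-[(3R,4R,5Z)-6-Ar*-4-(3,5-dimethoxyphenyl)-5-ethynyl-3-(4-methoxyphenyl)hex-5-en-1-yn-1-yl]-4,4,5,5-tetramethyl-1,3,2-dioxaborolane; 32 ethynylboronic acid pinacol ester
Product: 33 2,2'-[(1R,2R,3Z)-3-(Ar*-methylidene)-2-(3,5-dimethoxyphenyl)-1-(4-methoxyphenyl)-2,3-dihydro-1H-indene-5,7-diyl]bis(4,4,5,5-tetramethyl-1,3,2-dioxaborolane)
Conditions: Cp*RuCl(cod) (10 mol%), 1,2-dichloroethane, rt → 40 °C, 32 (3 equiv) added slowly
Reagents that add atoms: none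
Why: The Cp*RuCl fragment, freed from cod, binds both alkynes of 31 and couples them oxidatively to a ruthenacyclopentatriene; this forms C3a–C7a and closes the five-membered carbocycle across the three-carbon tether C3–C2–C1, after which 32 adds across one ruthenium–carbon bond and reductive elimination forms C4–C5 and C6–C7, closing the benzene ring. The closest known reaction type is the Cp*RuCl(cod)-catalysed (2+2+2) cycloaddition of 1,6-diynes with one substituted (including boryl) terminus and terminal alkynes, ethynylboronate among them. No stereocentre is formed, and the neutral, base-free conditions should leave C1, C2, the Z alkene and both dihydrofuran centres as set. The step needs 5,7 (meta) and not 6,7 (ortho) placement of the two boryl groups: the bulky boronate on the C7 terminus and the free C–H on the C4 terminus should make 32 enter at the unhindered end with its own boronate turned away from C7. It also needs cross-cycloaddition to outrun trimerisation of 32, which slow addition and the pre-organised diyne (two aryl groups and an sp2 carbon in the tether) should favour. The Z geometry is not at risk here, because the alkene is never a reacting centre and the C4–H that crowds its aryl group only appears as the ring forms.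

Step 17
Reactants: 33 2,2'-[(1R,2R,3Z)-3-(Ar*-methylidene)-2-(3,5-dimethoxyphenyl)-1-(4-methoxyphenyl)-2,3-dihydro-1H-indene-5,7-diyl]bis(4,4,5,5-tetramethyl-1,3,2-dioxaborolane)
Product: 34 (1R,2R,3Z)-3-(Ar*-methylidene)-2-(3,5-dimethoxyphenyl)-1-(4-methoxyphenyl)-2,3-dihydro-1H-indene-5,7-diol
Conditions: NaBO3·4H2O, THF–H2O, rt
Reagents that add atoms: sodium perborate, O[B-]1(O)OO[B-](O)(O)OO1.[Na+].[Na+]
Why: Perborate oxidation of both aryl C–B bonds (boron-to-oxygen 1,2-aryl shift, then hydrolysis) under mild, nearly neutral conditions that should not touch the alkene.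

Step 18
Reactants: 34 (1R,2R,3Z)-3-(Ar*-methylidene)-2-(3,5-dimethoxyphenyl)-1-(4-methoxyphenyl)-2,3-dihydro-1H-indene-5,7-diol
Product: 35 (1R,2R,3Z)-2-(3,5-dihydroxyphenyl)-3-{[(2S,3S)-3-(3,5-dihydroxyphenyl)-2-(4-hydroxyphenyl)-2,3-dihydro-1-benzofuran-5-yl]methylidene}-1-(4-hydroxyphenyl)-2,3-dihydro-1H-indene-5,7-diol (CNP0184753.4)
Conditions: BBr3 (excess), CH2Cl2, −78 → 0 °C; MeOH at −78 °C
Reagents that add atoms: none
Why: Lewis-acid cleavage of the six aryl methyl ethers (bromide attack on the O-methyl of the boron-complexed ether); the low temperature and cold quench are meant to limit protonation of the exocyclic alkene, and the trans dihydrofuran is the thermodynamic isomer.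

**Compound list**

1 | 5-bromo-2-hydroxybenzonitrile | N#Cc1cc(Br)ccc1O | starting material
2 | 4-methoxybenzyl chloride | COc1ccc(CCl)cc1 | starting material
3 | 5-bromo-2-[(4-methoxyphenyl)methoxy]benzonitrile | COc1ccc(COc2ccc(Br)cc2C#N)cc1 | intermediate
4 | 1-bromo-3,5-dimethoxybenzene | COc1cc(Br)cc(OC)c1 | starting material
5 | 3,5-dimethoxyphenylmagnesium bromide | COc1cc([Mg]Br)cc(OC)c1 | intermediate (not isolated)
6 | {5-bromo-2-[(4-methoxyphenyl)methoxy]phenyl}(3,5-dimethoxyphenyl)methanimine | COc1ccc(COc2ccc(Br)cc2C(=N)c2cc(OC)cc(OC)c2)cc1 | intermediate (not isolated)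
7 | {5-bromo-2-[(4-methoxyphenyl)methoxy]phenyl}(3,5-dimethoxyphenyl)methanone hydrazone | COc1ccc(COc2ccc(Br)cc2C(=NN)c2cc(OC)cc(OC)c2)cc1 | intermediate
8 | {5-bromo-2-[(4-methoxyphenyl)methoxy]phenyl}(3,5-dimethoxyphenyl)diazomethane | COc1ccc(COc2ccc(Br)cc2C(=[N+]=[N-])c2cc(OC)cc(OC)c2)cc1 | intermediate (not isolated)
9 | (2R,3S)-5-bromo-3-(3,5-dimethoxyphenyl)-2-(4-methoxyphenyl)-2,3-dihydro-1-benzofuran (cis) | Brc1ccc2c(c1)[C@H](c1cc(OC)cc(OC)c1)[C@H](c1ccc(OC)cc1)O2 | intermediate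
10 | (2S,3S)-5-bromo-3-(3,5-dimethoxyphenyl)-2-(4-methoxyphenyl)-2,3-dihydro-1-benzofuran (trans) | Brc1ccc2c(c1)[C@H](c1cc(OC)cc(OC)c1)[C@@H](c1ccc(OC)cc1)O2 | intermediate
11 | Ar*-lithium | [Li]c1ccc2c(c1)[C@H](c1cc(OC)cc(OC)c1)[C@@H](c1ccc(OC)cc1)O2 | intermediate (not isolated)
12 | (2S,3S)-3-(3,5-dimethoxyphenyl)-2-(4-methoxyphenyl)-2,3-dihydro-1-benzofuran-5-carbaldehyde | O=Cc1ccc2c(c1)[C@H](c1cc(OC)cc(OC)c1)[C@@H](c1ccc(OC)cc1)O2 | intermediate
13 | 1-ethynyl-3,5-dimethoxybenzene | C#Cc1cc(OC)cc(OC)c1 | starting material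
14 | [(3,5-dimethoxyphenyl)ethynyl](ethyl)zinc | CC[Zn]C#Cc1cc(OC)cc(OC)c1 | intermediate (not isolated)
15 | (1S)-1-Ar*-3-(3,5-dimethoxyphenyl)prop-2-yn-1-ol | O[C@H](C#Cc1cc(OC)cc(OC)c1)c1ccc2c(c1)[C@H](c1cc(OC)cc(OC)c1)[C@@H](c1ccc(OC)cc1)O2 | intermediate
16 | (1S,2Z)-1-Ar*-3-(3,5-dimethoxyphenyl)-2-(tributylstannyl)prop-2-en-1-ol | O[C@H](/C([Sn](CCCC)(CCCC)CCCC)=C/c1cc(OC)cc(OC)c1)c1ccc2c(c1)[C@H](c1cc(OC)cc(OC)c1)[C@@H](c1ccc(OC)cc1)O2 | intermediate (not isolated)
17 | (1S,2Z)-1-Ar*-3-(3,5-dimethoxyphenyl)-2-iodoprop-2-en-1-ol | O[C@H](/C(I)=C/c1cc(OC)cc(OC)c1)c1ccc2c(c1)[C@H](c1cc(OC)cc(OC)c1)[C@@H](c1ccc(OC)cc1)O2 | intermediate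
18 | trimethylsilylacetylene | C#C[Si](C)(C)C | starting material
19 | (1S,2E)-1-Ar*-2-[(3,5-dimethoxyphenyl)methylidene]-4-(trimethylsilyl)but-3-yn-1-ol | O[C@H](/C(C#C[Si](C)(C)C)=C/c1cc(OC)cc(OC)c1)c1ccc2c(c1)[C@H](c1cc(OC)cc(OC)c1)[C@@H](c1ccc(OC)cc1)O2 | intermediate
20 | 4-methoxyphenylacetic acid | COc1ccc(CC(=O)O)cc1 | starting material
21 | (1S,2E)-1-Ar*-2-[(3,5-dimethoxyphenyl)methylidene]-4-(trimethylsilyl)but-3-yn-1-yl (4-methoxyphenyl)acetate | COc1ccc(CC(=O)O[C@H](/C(C#C[Si](C)(C)C)=C/c2cc(OC)cc(OC)c2)c2ccc3c(c2)[C@H](c2cc(OC)cc(OC)c2)[C@@H](c2ccc(OC)cc2)O3)cc1 | intermediate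
22 | (Z)-trimethylsilyl ketene acetal of 21 | COc1ccc(/C=C(\O[Si](C)(C)C)O[C@H](/C(C#C[Si](C)(C)C)=C/c2cc(OC)cc(OC)c2)c2ccc3c(c2)[C@H](c2cc(OC)cc(OC)c2)[C@@H](c2ccc(OC)cc2)O3)cc1 | intermediate (not isolated)
23 | trimethylsilyl ester of 24 | COc1ccc([C@@H]([C@@H](/C(C#C[Si](C)(C)C)=C/c2ccc3c(c2)[C@H](c2cc(OC)cc(OC)c2)[C@@H](c2ccc(OC)cc2)O3)c2cc(OC)cc(OC)c2)C(=O)O[Si](C)(C)C)cc1 | intermediate (not isolated)
24 | (2R,3R,4Z)-5-Ar*-3-(3,5-dimethoxyphenyl)-2-(4-methoxyphenyl)-4-[(trimethylsilyl)ethynyl]pent-4-enoic acid | COc1ccc([C@@H]([C@@H](/C(C#C[Si](C)(C)C)=C/c2ccc3c(c2)[C@H](c2cc(OC)cc(OC)c2)[C@@H](c2ccc(OC)cc2)O3)c2cc(OC)cc(OC)c2)C(=O)O)cc1 | intermediate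
25 | (2R,3R,4Z)-5-Ar*-3-(3,5-dimethoxyphenyl)-2-(4-methoxyphenyl)-4-[(trimethylsilyl)ethynyl]pent-4-en-1-ol | COc1ccc([C@@H]([C@@H](/C(C#C[Si](C)(C)C)=C/c2ccc3c(c2)[C@H](c2cc(OC)cc(OC)c2)[C@@H](c2ccc(OC)cc2)O3)c2cc(OC)cc(OC)c2)CO)cc1 | intermediate
26 | (2R,3R,4Z)-5-Ar*-3-(3,5-dimethoxyphenyl)-2-(4-methoxyphenyl)-4-[(trimethylsilyl)ethynyl]pent-4-enal | COc1ccc([C@@H]([C@@H](/C(C#C[Si](C)(C)C)=C/c2ccc3c(c2)[C@H](c2cc(OC)cc(OC)c2)[C@@H](c2ccc(OC)cc2)O3)c2cc(OC)cc(OC)c2)C=O)cc1 | intermediate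
27 | (3S,4R,5Z)-6-Ar*-1,1-dibromo-4-(3,5-dimethoxyphenyl)-3-(4-methoxyphenyl)-5-[(trimethylsilyl)ethynyl]hexa-1,5-diene | COc1ccc([C@@H]([C@@H](/C(C#C[Si](C)(C)C)=C/c2ccc3c(c2)[C@H](c2cc(OC)cc(OC)c2)[C@@H](c2ccc(OC)cc2)O3)c2cc(OC)cc(OC)c2)C=C(Br)Br)cc1 | intermediate
28 | lithium acetylide from 27 (C1 alkyne lithiated, enyne alkyne silylated) | COc1ccc([C@@H]([C@@H](/C(C#C[Si](C)(C)C)=C/c2ccc3c(c2)[C@H](c2cc(OC)cc(OC)c2)[C@@H](c2ccc(OC)cc2)O3)c2cc(OC)cc(OC)c2)C#C[Li])cc1 | intermediate (not isolated)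
29 | potassium {(3R,4R,5Z)-6-Ar*-4-(3,5-dimethoxyphenyl)-3-(4-methoxyphenyl)-5-[(trimethylsilyl)ethynyl]hex-5-en-1-yn-1-yl}trifluoroborate | COc1ccc([C@@H]([C@@H](/C(C#C[Si](C)(C)C)=C/c2ccc3c(c2)[C@H](c2cc(OC)cc(OC)c2)[C@@H](c2ccc(OC)cc2)O3)c2cc(OC)cc(OC)c2)C#C[B-](F)(F)F)cc1.[K+] | intermediate (not isolated)
30 | potassium {(3R,4R,5Z)-6-Ar*-4-(3,5-dimethoxyphenyl)-5-ethynyl-3-(4-methoxyphenyl)hex-5-en-1-yn-1-yl}trifluoroborate | COc1ccc([C@@H]([C@@H](/C(C#C)=C/c2ccc3c(c2)[C@H](c2cc(OC)cc(OC)c2)[C@@H](c2ccc(OC)cc2)O3)c2cc(OC)cc(OC)c2)C#C[B-](F)(F)F)cc1.[K+] | intermediate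
31 | 2-[(3R,4R,5Z)-6-Ar*-4-(3,5-dimethoxyphenyl)-5-ethynyl-3-(4-methoxyphenyl)hex-5-en-1-yn-1-yl]-4,4,5,5-tetramethyl-1,3,2-dioxaborolane (1,6-diyne, key-step precursor) | COc1ccc([C@@H]([C@@H](/C(C#C)=C/c2ccc3c(c2)[C@H](c2cc(OC)cc(OC)c2)[C@@H](c2ccc(OC)cc2)O3)c2cc(OC)cc(OC)c2)C#CB2OC(C)(C)C(C)(C)O2)cc1 | intermediate
32 | ethynylboronic acid pinacol ester | C#CB1OC(C)(C)C(C)(C)O1 | starting material
33 | indane 5,7-bis(pinacol boronate), hexamethyl ether (1R,2R,3Z; key-step product) | COc1ccc([C@@H]2c3c(B4OC(C)(C)C(C)(C)O4)cc(B4OC(C)(C)C(C)(C)O4)cc3/C(=C\c3ccc4c(c3)[C@H](c3cc(OC)cc(OC)c3)[C@@H](c3ccc(OC)cc3)O4)[C@H]2c2cc(OC)cc(OC)c2)cc1 | intermediate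
34 | (1R,2R,3Z)-3-(Ar*-methylidene)-2-(3,5-dimethoxyphenyl)-1-(4-methoxyphenyl)-2,3-dihydro-1H-indene-5,7-diol | COc1ccc([C@@H]2c3c(O)cc(O)cc3/C(=C\c3ccc4c(c3)[C@H](c3cc(OC)cc(OC)c3)[C@@H](c3ccc(OC)cc3)O4)[C@H]2c2cc(OC)cc(OC)c2)cc1 | intermediate
35 | CNP0184753.4, (1R,2R,3Z)-2-(3,5-dihydroxyphenyl)-3-{[(2S,3S)-3-(3,5-dihydroxyphenyl)-2-(4-hydroxyphenyl)-2,3-dihydro-1-benzofuran-5-yl]methylidene}-1-(4-hydroxyphenyl)-2,3-dihydro-1H-indene-5,7-diol | Oc1ccc([C@@H]2c3c(O)cc(O)cc3/C(=C\c3ccc4c(c3)[C@H](c3cc(O)cc(O)c3)[C@@H](c3ccc(O)cc3)O4)[C@H]2c2cc(O)cc(O)c2)cc1 | target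

**Step count**

Total: 18 steps. Longest linear sequence: 18 steps (1 → 35); all other inputs are commercial.

**Steps most likely to fail**

1. Step 16 (key cycloaddition). What may go wrong: loss of the C(sp)–B bond of 31 by protodeborylation on handling; slow entry of the bulky boryl alkyne into the ruthenacycle, so that 32 trimerises on its own; or competing ortho (6,7) insertion. Fallback: set out from dibromide 27 and carry a halogen instead of boron on the C7 terminus. TBAF·3H2O in DMF at 60 °C should eliminate HBr and cleave the C–Si bond in one operation to give the bromodiyne (3R,4R,5Z)-6-Ar*-1-bromo-4-(3,5-dimethoxyphenyl)-5-ethynyl-3-(4-methoxyphenyl)hex-5-en-1-yne F1. Haloalkyne termini are tolerated in Cp*RuCl(cod) cycloadditions, so F1 with 32 under the conditions of step 16 should give the 7-bromo-5-boronate indane F2. Miyaura borylation of F2 (Pd(dppf)Cl2, B2pin2, KOAc, dioxane, 90 °C) then comes back to the route at 33.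

2. Step 18 (global demethylation). What may go wrong: protonation of the crowded exocyclic alkene by the Lewis acid or adventitious HBr, with Z-to-E isomerisation (relief of the C4–H/aryl contact), and reversible opening of the dihydrofuran C2–O bond, before all six ethers are cleaved. Fallback: accept the thermodynamic alkene and correct it afterwards. From 34, BBr3 at room temperature driven to completion should give the E-configured octaphenol F3 (the trans dihydrofuran recloses as the stable isomer). Contra-thermodynamic E-to-Z photoisomerisation of F3 (365 nm, degassed MeOH) should then enrich 35, which is separated by reversed-phase HPLC with recycling of F3; the fallback comes back at 35.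

3. Step 10 (Ireland–Claisen rearrangement). What may go wrong: mixed enolate geometry giving the C1 epimer, or ionisation of the benzylic allylic ester before rearrangement, eroding the chirality transfer. Fallback: remove the enolate from the problem by an aldehyde-level Claisen rearrangement. From carbinol 19, copper-catalysed C–O coupling (CuI, 3,4,7,8-tetramethyl-1,10-phenanthroline, Cs2CO3, toluene, 80 °C) with (E)-1-(2-iodoethenyl)-4-methoxybenzene F4 (from 4-ethynylanisole, Cp2Zr(H)Cl then I2) should give the (E)-allyl vinyl ether F5, whose geometry is fixed by the vinyl iodide. Heating F5 in base-free toluene at 110 °C should rearrange it through the same all-equatorial chair directly to aldehyde 26, where the fallback comes back to the route, bypassing 21, 24 and 25.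

**Further compounds**

F1 | step 16 | (3R,4R,5Z)-6-Ar*-1-bromo-4-(3,5-dimethoxyphenyl)-5-ethynyl-3-(4-methoxyphenyl)hex-5-en-1-yne | COc1ccc([C@@H]([C@@H](/C(C#C)=C/c2ccc3c(c2)[C@H](c2cc(OC)cc(OC)c2)[C@@H](c2ccc(OC)cc2)O3)c2cc(OC)cc(OC)c2)C#CBr)cc1
F2 | step 16 | 2-[(1R,2R,3Z)-3-(Ar*-methylidene)-7-bromo-2-(3,5-dimethoxyphenyl)-1-(4-methoxyphenyl)-2,3-dihydro-1H-inden-5-yl]-4,4,5,5-tetramethyl-1,3,2-dioxaborolane | COc1ccc([C@@H]2c3c(Br)cc(B4OC(C)(C)C(C)(C)O4)cc3/C(=C\c3ccc4c(c3)[C@H](c3cc(OC)cc(OC)c3)[C@@H](c3ccc(OC)cc3)O4)[C@H]2c2cc(OC)cc(OC)c2)cc1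
F3 | step 18 | (1R,2R,3E)-isomer of 35 | Oc1ccc([C@@H]2c3c(O)cc(O)cc3/C(=C/c3ccc4c(c3)[C@H](c3cc(O)cc(O)c3)[C@@H](c3ccc(O)cc3)O4)[C@H]2c2cc(O)cc(O)c2)cc1
F4 | step 10 | (E)-1-(2-iodoethenyl)-4-methoxybenzene | COc1ccc(/C=C/I)cc1
F5 | step 10 | (E)-2-(4-methoxyphenyl)ethenyl ether of carbinol 19 | COc1ccc(/C=C/O[C@H](/C(C#C[Si](C)(C)C)=C/c2cc(OC)cc(OC)c2)c2ccc3c(c2)[C@H](c2cc(OC)cc(OC)c2)[C@@H](c2ccc(OC)cc2)O3)cc1
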